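The six-membered carbocycle C5–C10 is traced back to a cyclopentene. Ring carbon C5, which carries the side chain, is deleted, leaving the cis-fused lactone 7-methyl-2-oxabicyclo[3.3.0]oct-6-en-3-one. Forward, C5 returns as dibromocarbene across C6=C10. Silver-assisted loss of the endo bromide then opens the C6–C10 bond, enlarges the ring, lets (R)-2-methylbutanoate bond to C6 anti to C11, and leaves bromine on C5 for attaching the C1–C4 chain. The feature exploited is the allylic triad C6 (acyloxy)–C5 (alkyl)=C10 (methyl) of the cyclohexene ring, next to the lactone-bearing C7. The precursor is the convex-face gem-dibromocyclopropane of that lactone, used with the free acid.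

Key step: step 5

Numbering used (target): side chain C1 (CH2OH) to C4 (CH, methyl C15); carbocycle C5 (chain), C6 (acyloxy), C7, C8 (lactone O), C9, C10 (methyl C14); lactone C11 (on C7), C12 (C=O), C13 (=CH2).

Remark: 1 is taken from freshly cracked commercial methylcyclopentadiene dimer, which also contains the 2-methyl isomer; the cycloadducts of that isomer are removed by fractional distillation after step 1 and chromatography after step 2.

Step 1
Reactants: 1 1-methylcyclopenta-1,3-diene; 2 dichloroacetyl chloride
Product: 4 racemic cis-7,7-dichloro-3-methylbicyclo[3.2.0]hept-2-en-6-one, via dichloroketene 3 (not isolated)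
Conditions: Et3N (slow addition), hexane, 0 °C to rt; fractional distillation
Reagents that add atoms: none
Why: Ketene–diene (2+2) cycloaddition in which the electrophilic carbonyl carbon of dichloroketene bonds to the unsubstituted diene terminus of 1 (ring position 4), so the developing allyl cation is stabilised at its methyl-bearing end and closure gives the cis-fused 3-methyl adduct as a racemate.

Step 2
Reactants: 4 racemic cis-7,7-dichloro-3-methylbicyclo[3.2.0]hept-2-en-6-one
Product: 5 racemic cis-3-methylbicyclo[3.2.0]hept-2-en-6-one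
Conditions: Zn dust, AcOH, 50 °C; chromatography
Reagents that add atoms: none
Why: Reductive dechlorination of an α,α-dichloroketone by zinc in acetic acid, which leaves the trisubstituted alkene and the cis ring fusion untouched.

Step 3
Reactants: 5 racemic cis-3-methylbicyclo[3.2.0]hept-2-en-6-one
Product: 6 (1R,5S)-7-methyl-2-oxabicyclo[3.3.0]oct-6-en-3-one
Conditions: Baeyer–Villiger monooxygenase (selected from a panel; enantiopreference opposite to that of Acinetobacter cyclohexanone monooxygenase), NADP+ (cat.), phosphite dehydrogenase, Na2HPO3, air, Tris buffer pH 8, 25 °C; chromatography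
Reagents that add atoms: dioxygen, O=O
Why: Enzymatic Baeyer–Villiger oxidation run as a regiodivergent parallel kinetic resolution, a benchmark reaction of bicyclo[3.2.0]hept-2-en-6-ones, in which the (1S,5R)-ketone should undergo bridgehead migration with retention to the normal lactone 6 while its antipode is diverted to the separable 3-oxa regioisomer, so that C7 and C8 are fixed here.

Step 4
Reactants: 6 (1R,5S)-7-methyl-2-oxabicyclo[3.3.0]oct-6-en-3-one; 7 bromoform
Product: 9 (1S,2S,4R,6R)-3,3-dibromo-4-methyl-7-oxatricyclo[4.3.0.0^2,4]nonan-8-one, via dibromocarbene 8 (not isolated)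
Conditions: KOtBu (added in portions), hexane/toluene, −20 to 0 °C; cold work-up, used at once
Reagents that add atoms: none
Why: Dibromocarbene cycloaddition under anhydrous Doering–Hoffmann conditions, in which the electrophilic carbene adds to the electron-rich trisubstituted alkene from the convex face of the cis-bicyclo[3.3.0]octene (anti to the lactone ring) while the excess bromoform consumes the alkoxide faster than the lactone can.

Step 5
Reactants: 9 (1S,2S,4R,6R)-3,3-dibromo-4-methyl-7-oxatricyclo[4.3.0.0^2,4]nonan-8-one; 10 (R)-2-methylbutanoic acid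
Product: 13 (3aR,4S,7aR)-5-bromo-6-methyl-2-oxo-2,3,3a,4,7,7a-hexahydro-1-benzofuran-4-yl (2R)-2-methylbutanoate, via silver (R)-2-methylbutanoate 11 (not isolated), via 2-bromocyclohexenyl cation 12 (not isolated)
Conditions: 10 (5 equiv), Ag2O (0.75 equiv), 4 Å molecular sieves, CH2Cl2, rt; then 9, 0 °C to rt, dark
Reagents that add atoms: none
Why: Monovalent silver pulls off the endo bromide (the one lying over the five-membered ring) while the C6–C10 bond opens in a disrotatory two-electron electrocyclic process, so the bicyclo[3.1.0]hexane unit becomes the ring-contained 2-bromoallyl cation 12 with bromine on the inserted C5. The closest known reaction type is the silver-promoted ring expansion of 6,6-dibromobicyclo[3.1.0]hexanes with capture by acetate to give 2-bromocyclohex-2-enyl esters. The six-membered ring is formed not by cyclisation but by cleavage of the zero-atom bridge C6–C10 of the cyclopropane-fused cyclopentane, which places C5 between C6 and C10. The new stereocentre C6 is set by carboxylate attack on the convex face of the cis-fused bicyclic cation, anti to C11 on the neighbouring C7. The step needs C6 over the tertiary terminus C10 and capture over proton loss from C9 or C14: the C6 ester with the tetrasubstituted C5=C10 alkene is the thermodynamic product because a tertiary C10 ester would re-ionise in the excess free acid, and the water-free, weakly basic medium at low temperature disfavours elimination. Any allylic dibromide formed by premature opening of the labile 9 should converge on the same cation under these conditions.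

Step 6
Reactants: 14 (R)-γ-valerolactone
Product: 15 (R)-pentane-1,4-diol
Conditions: LiAlH4, THF, 0 °C to rt; Fieser work-up
Reagents that add atoms: none
Why: Hydride reduction of a lactone to the diol, in which the carbinol stereocentre takes no part.

Step 7
Reactants: 15 (R)-pentane-1,4-diol
Product: 16 (2R)-5-{[tert-butyl(dimethyl)silyl]oxy}pentan-2-ol
Conditions: TBSCl (1.0 equiv), imidazole, CH2Cl2, −10 to 0 °C
Reagents that add atoms: tert-butyldimethylsilyl chloride, CC(C)(C)[Si](C)(C)Cl
Why: Sterically controlled monosilylation, the unhindered primary hydroxyl reacting well ahead of the secondary one.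

Step 8
Reactants: 16 (2R)-5-{[tert-butyl(dimethyl)silyl]oxy}pentan-2-ol
Product: 17 tert-butyl{[(4S)-4-iodopentyl]oxy}dimethylsilane
Conditions: PPh3, I2, N-methylimidazole, CH2Cl2, −10 °C
Reagents that add atoms: iodine, II
Why: Appel-type iodination, in which iodide displaces the alkoxyphosphonium ion by an SN2 path and so inverts the carbinol centre to the (S)-iodide, the low temperature limiting iodide–iodide exchange.

Step 9
Reactants: 17 tert-butyl{[(4S)-4-iodopentyl]oxy}dimethylsilane; 13 (3aR,4S,7aR)-5-bromo-6-methyl-2-oxo-2,3,3a,4,7,7a-hexahydro-1-benzofuran-4-yl (2R)-2-methylbutanoate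
Product: 20 (3aR,4S,7aR)-5-[(2S)-5-{[tert-butyl(dimethyl)silyl]oxy}pentan-2-yl]-6-methyl-2-oxo-2,3,3a,4,7,7a-hexahydro-1-benzofuran-4-yl (2R)-2-methylbutanoate, via secondary alkyllithium 18 (not isolated), via mixed dialkylzinc 19 (not isolated)
Conditions: t-BuLi (2.2 equiv), pentane/Et2O 3:2, −100 °C; Me3SiCH2ZnBr·LiBr, THF, −100 to −30 °C; then 13, [Pd2I2(PtBu3)2] (3 mol%), −25 °C to rt
Reagents that add atoms: none
Why: Stereoretentive Negishi cross-coupling, in which iodine–lithium exchange at −100 °C and transmetalation to the configurationally stable mixed dialkylzinc both proceed with retention, and oxidative addition of the C5–Br bond to zerovalent palladium, transmetalation and reductive elimination then transfer the secondary alkyl group with retention, setting C4 as S.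

Step 10
Reactants: 20 (3aR,4S,7aR)-5-[(2S)-5-{[tert-butyl(dimethyl)silyl]oxy}pentan-2-yl]-6-methyl-2-oxo-2,3,3a,4,7,7a-hexahydro-1-benzofuran-4-yl (2R)-2-methylbutanoate
Product: 24 (3aR,4S,7aR)-5-[(2S)-5-{[tert-butyl(dimethyl)silyl]oxy}pentan-2-yl]-6-methyl-3-methylidene-2-oxo-2,3,3a,4,7,7a-hexahydro-1-benzofuran-4-yl (2R)-2-methylbutanoate, via lithium lactone enolate 21 (not isolated), via Mannich base 22 (not isolated), via trimethylammonium iodide 23 (not isolated)
Conditions: LiN(SiMe3)2 (1.05 equiv), THF, −78 °C; CH2=NMe2+ I−, −78 °C to rt; then MeI, CH2Cl2, rt; then aq. NaHCO3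
Reagents that add atoms: N,N-dimethylmethyleneiminium iodide (Eschenmoser's salt), C=[N+](C)C.[I-]
Why: α-Methylenation by Mannich reaction of the lactone enolate followed by quaternisation and base-induced elimination of trimethylamine, the amide base removing the more acidic, unhindered C11–H of the lactone in preference to the tertiary α-H of the branched ester, with no stereocentre created.

Step 11
Reactants: 24 (3aR,4S,7aR)-5-[(2S)-5-{[tert-butyl(dimethyl)silyl]oxy}pentan-2-yl]-6-methyl-3-methylidene-2-oxo-2,3,3a,4,7,7a-hexahydro-1-benzofuran-4-yl (2R)-2-methylbutanoate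
Product: 25 (3aR,4S,7aR)-5-[(2S)-5-hydroxypentan-2-yl]-6-methyl-3-methylidene-2-oxo-2,3,3a,4,7,7a-hexahydro-1-benzofuran-4-yl (2R)-2-methylbutanoate
Conditions: HF·pyridine, THF/pyridine, 0 °C to rt
Reagents that add atoms: none
Why: Fluoride-mediated cleavage of the primary silyl ether under buffered conditions that should leave the α-methylene lactone and the allylic ester untouched.

Compound list
1 | 1-methylcyclopenta-1,3-diene (from cracked commercial dimer) | CC1=CC=CC1 | starting material
2 | dichloroacetyl chloride | ClC(Cl)C(=O)Cl | starting material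
3 | dichloroketene (formed in the flask) | ClC(Cl)=C=O | intermediate
4 | racemic cis-7,7-dichloro-3-methylbicyclo[3.2.0]hept-2-en-6-one ((1S,5R) enantiomer drawn) | ClC1(Cl)C(=O)[C@@H]2CC(C)=C[C@H]12 | intermediate
5 | racemic cis-3-methylbicyclo[3.2.0]hept-2-en-6-one ((1S,5R) enantiomer drawn) | C1C(=O)[C@@H]2CC(C)=C[C@H]12 | intermediate
6 | (1R,5S)-7-methyl-2-oxabicyclo[3.3.0]oct-6-en-3-one (cis-fused; also (3aS,6aR)-5-methyl-3,3a,6,6a-tetrahydro-2H-cyclopenta[b]furan-2-one) | C1C(=O)O[C@@H]2CC(C)=C[C@H]12 | intermediate
7 | bromoform | BrC(Br)Br | starting material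
8 | dibromocarbene (formed in the flask) | Br[C]Br | intermediate
9 | (1S,2S,4R,6R)-3,3-dibromo-4-methyl-7-oxatricyclo[4.3.0.0^2,4]nonan-8-one (cyclopropane anti to the lactone ring) | C1C(=O)O[C@@H]2C[C@@]3(C)C(Br)(Br)[C@H]3[C@H]12 | intermediate
10 | (R)-2-methylbutanoic acid | CC[C@@H](C)C(=O)O | starting material
11 | silver (R)-2-methylbutanoate (formed in the flask) | CC[C@@H](C)C(=O)[O-].[Ag+] | intermediate
12 | cis-fused 2-bromocyclohexenyl (2-bromoallyl) cation, charge shared by C6 and C10 (formed in the flask) | C1C(=O)O[C@@H]2CC(C)=C(Br)[CH+][C@H]12 | intermediate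
13 | (3aR,4S,7aR)-5-bromo-6-methyl-2-oxo-2,3,3a,4,7,7a-hexahydro-1-benzofuran-4-yl (2R)-2-methylbutanoate | C1C(=O)O[C@@H]2CC(C)=C(Br)[C@@H](OC(=O)[C@H](C)CC)[C@H]12 | intermediate
14 | (R)-γ-valerolactone ((5R)-5-methyloxolan-2-one) | C[C@@H]1CCC(=O)O1 | starting material
15 | (R)-pentane-1,4-diol | C[C@@H](O)CCCO | intermediate
16 | (2R)-5-{[tert-butyl(dimethyl)silyl]oxy}pentan-2-ol | C[C@@H](O)CCCO[Si](C)(C)C(C)(C)C | intermediate
17 | tert-butyl{[(4S)-4-iodopentyl]oxy}dimethylsilane | C[C@H](I)CCCO[Si](C)(C)C(C)(C)C | intermediate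
18 | 5-(tert-butyldimethylsilyloxy)pentan-2-yllithium, configuration of 17 retained (formed in the flask) | C[C@H]([Li])CCCO[Si](C)(C)C(C)(C)C | intermediate
19 | [5-(tert-butyldimethylsilyloxy)pentan-2-yl](trimethylsilylmethyl)zinc, configuration retained (formed in the flask) | C[C@H]([Zn]C[Si](C)(C)C)CCCO[Si](C)(C)C(C)(C)C | intermediate
20 | (3aR,4S,7aR)-5-[(2S)-5-{[tert-butyl(dimethyl)silyl]oxy}pentan-2-yl]-6-methyl-2-oxo-2,3,3a,4,7,7a-hexahydro-1-benzofuran-4-yl (2R)-2-methylbutanoate | C1C(=O)O[C@@H]2CC(C)=C([C@@H](C)CCCO[Si](C)(C)C(C)(C)C)[C@@H](OC(=O)[C@H](C)CC)[C@H]12 | intermediate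
21 | lithium enolate of 20 at C11/C12 (formed in the flask) | C1=C(O[Li])O[C@@H]2CC(C)=C([C@@H](C)CCCO[Si](C)(C)C(C)(C)C)[C@@H](OC(=O)[C@H](C)CC)[C@H]12 | intermediate
22 | C11-(dimethylaminomethyl) lactone (Mannich base; C11 configuration immaterial, formed in the flask) | CN(C)CC1C(=O)O[C@@H]2CC(C)=C([C@@H](C)CCCO[Si](C)(C)C(C)(C)C)[C@@H](OC(=O)[C@H](C)CC)[C@H]12 | intermediate
23 | C11-(trimethylammoniomethyl) lactone iodide (formed in the flask) | C[N+](C)(C)CC1C(=O)O[C@@H]2CC(C)=C([C@@H](C)CCCO[Si](C)(C)C(C)(C)C)[C@@H](OC(=O)[C@H](C)CC)[C@H]12.[I-] | intermediate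
24 | (3aR,4S,7aR)-5-[(2S)-5-{[tert-butyl(dimethyl)silyl]oxy}pentan-2-yl]-6-methyl-3-methylidene-2-oxo-2,3,3a,4,7,7a-hexahydro-1-benzofuran-4-yl (2R)-2-methylbutanoate | C=C1C(=O)O[C@@H]2CC(C)=C([C@@H](C)CCCO[Si](C)(C)C(C)(C)C)[C@@H](OC(=O)[C@H](C)CC)[C@H]12 | intermediate
25 | (3aR,4S,7aR)-5-[(2S)-5-hydroxypentan-2-yl]-6-methyl-3-methylidene-2-oxo-2,3,3a,4,7,7a-hexahydro-1-benzofuran-4-yl (2R)-2-methylbutanoate (CNP0291605.2) | C=C1C(=O)O[C@@H]2CC(C)=C([C@@H](C)CCCO)[C@@H](OC(=O)[C@H](C)CC)[C@H]12 | target

Total step count: 11. Longest linear sequence: 8 steps (steps 1 to 5, then 9 to 11); steps 6 to 8 build the side-chain iodide in parallel.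

Steps most likely to fail, in order of risk.

The key step 5 carries the main risk. The bromoallyl cation may lose a proton from C9 or C14 faster than the hindered carboxylate traps it, or the carboxylate may be captured at C10 or syn to C11 without equilibrating. The fallback sets out from 9 and runs the ring expansion as a silver-promoted hydrolysis (AgNO3, CaCO3, acetone/water, 0 °C to rt). Water in large excess should trap the cation at C6 from the convex face and give the allylic alcohol (3aS,4S,7aR)-5-bromo-4-hydroxy-6-methyl-3a,4,7,7a-tetrahydro-1-benzofuran-2(3H)-one F1. Carbodiimide esterification of F1 with 10 (EDC·HCl, DMAP, CH2Cl2, 0 °C) then returns to the route at 13.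

Step 9 is next. Oxidative addition and transmetalation at the doubly flanked C5 bromide may be slow at the low temperature that keeps the zinc reagent configurationally intact, so conversion may stall or C4 may partly epimerise. The fallback sets out from 13 with a Suzuki–Miyaura coupling (Pd(OAc)2, SPhos, K3PO4, toluene/water, 60 °C). The partner is the alkenylboronate 2-[5-(tert-butyldimethylsilyloxy)pent-1-en-2-yl]-4,4,5,5-tetramethyl-1,3,2-dioxaborolane F2, made from commercial tert-butyldimethyl(pent-4-yn-1-yloxy)silane by copper-catalysed Markovnikov protoboration (CuCl, N-heterocyclic carbene ligand, B2pin2, MeOH). This should give the diene (3aR,4S,7aR)-5-[5-(tert-butyldimethylsilyloxy)pent-1-en-2-yl]-6-methyl-2-oxo-2,3,3a,4,7,7a-hexahydro-1-benzofuran-4-yl (2R)-2-methylbutanoate F3. Hydrogenation of its 1,1-disubstituted alkene with a chiral iridium phosphine–oxazoline catalyst ([Ir(cod)(L*)]BArF, H2, CH2Cl2), which should not reduce the tetrasubstituted ring alkene, sets C4 under catalyst control and returns to the route at 20; any C4 epimer is a separable diastereomer.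

Step 3 is the third. The monooxygenase may discriminate the enantiomers of the methylated ketone poorly, so that 6 forms in low enantiomeric purity or mixed with its regioisomer. The fallback sets out from 5 with a chemical Baeyer–Villiger oxidation (30% H2O2, AcOH, 0 °C), which should give racemic 7-methyl-2-oxabicyclo[3.3.0]oct-6-en-3-one F4. Aminolysis with (S)-1-phenylethylamine (neat, 80 °C) gives two diastereomeric hydroxy amides, from which 2-[(1S,5R)-5-hydroxy-3-methylcyclopent-2-en-1-yl]-N-[(1S)-1-phenylethyl]acetamide F5 is separated by crystallisation or chromatography. Acid-mediated relactonisation of F5 (2 M H2SO4, dioxane, 80 °C) returns to the route at 6.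

Further compounds
F1 | step 5 | (3aS,4S,7aR)-5-bromo-4-hydroxy-6-methyl-3a,4,7,7a-tetrahydro-1-benzofuran-2(3H)-one | C1C(=O)O[C@@H]2CC(C)=C(Br)[C@@H](O)[C@H]12
F2 | step 9 | 2-[5-(tert-butyldimethylsilyloxy)pent-1-en-2-yl]-4,4,5,5-tetramethyl-1,3,2-dioxaborolane | C=C(CCCO[Si](C)(C)C(C)(C)C)B1OC(C)(C)C(C)(C)O1
F3 | step 9 | (3aR,4S,7aR)-5-[5-(tert-butyldimethylsilyloxy)pent-1-en-2-yl]-6-methyl-2-oxo-2,3,3a,4,7,7a-hexahydro-1-benzofuran-4-yl (2R)-2-methylbutanoate | C1C(=O)O[C@@H]2CC(C)=C(C(=C)CCCO[Si](C)(C)C(C)(C)C)[C@@H](OC(=O)[C@H](C)CC)[C@H]12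
F4 | step 3 | racemic cis-7-methyl-2-oxabicyclo[3.3.0]oct-6-en-3-one ((1R,5S) enantiomer drawn) | C1C(=O)O[C@@H]2CC(C)=C[C@H]12
F5 | step 3 | 2-[(1S,5R)-5-hydroxy-3-methylcyclopent-2-en-1-yl]-N-[(1S)-1-phenylethyl]acetamide | O=C(N[C@@H](C)c1ccccc1)C[C@H]1C=C(C)C[C@H]1O
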